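**Plan**

1. The target is a germacranolide: a ten-membered carbocycle C1–C10 with a 1,10-epoxide, a C2 ketone, a (Z)-C3=C4 alkene and C5–OH, a cis-fused α-methylene-γ-lactone (O6, C6, C7, C11, C12; C13 methylene) and a tiglate on O8.
2. Enabling feature: C2 is an acyl carbon between the epoxide carbon C1 and the vinyl carbon C3, so C2–C3 is an acyl–vinyl bond of the ten-membered ring. It is cut last, to a (Z)-vinyl iodide and an S-2-pyridyl epoxy thioester; the forward ring closure is a nickel-catalysed reductive acyl–vinyl coupling that should give the unprotected target directly.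
3. Earlier cuts: C2 oxidation level and the C1/C10 epoxide (Sharpless), lactone C12–O6 and the O8 ester, C7–C8 (indium allylation), C7=C11 (cross metathesis), C5–C6 (allylboration).
4. Forward order: iodoenal → anti diol → dioxolane → allyl bromide; union with the C8–C10/C1/C2 aldehyde; tiglate; γ-lactone ring; epoxide ring; ten-membered ring last.
5. Stereochemistry: C5/C6 from a reagent-controlled (E)-γ-silylallyl-Ipc2B addition with Tamao oxidation; C7/C8 from the chair indium allylation steered by the dioxolane; C1/C10 from Sharpless epoxidation with D-(−)-tartrate; 3Z from chelation-controlled carbomagnesiation; 1(10)E and the tiglate E from purchased materials.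

Key step: step 14

Remark: names of later intermediates use germacrane numbering of the target (ring C1–C10, C11–C13 lactone carbons, C14 on C10, C15 on C4; "2,3-seco" means the C2–C3 bond is absent); allyl(diisopropylamino)dimethylsilane, methyl 2-(bromomethyl)acrylate, (E)-3-methylpent-2-en-4-yn-1-ol and tiglic acid are taken as purchased.

Step 1
Reactants: 1 prop-2-yn-1-ol
Product: 3 (Z)-3-iodo-2-methylprop-2-en-1-ol, via alkenylmagnesium alkoxide 2 (not isolated)
Conditions: MeMgBr (3 equiv), CuI (10 mol %), THF, −10 → 23 °C; then I2, −78 → 0 °C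
Reagents that add atoms: methylmagnesium bromide, C[Mg]Br; iodine, II
Why: Copper-catalysed anti-carbomagnesiation of the propargylic magnesium alkoxide gives a chelated alkenylmagnesium with Mg cis to CH2O, and iodinolysis with retention should give the Z iodoalkene that becomes C3=C4.

Step 2
Reactants: 3 (Z)-3-iodo-2-methylprop-2-en-1-ol
Product: 4 (Z)-3-iodo-2-methylprop-2-enal
Conditions: MnO2, CH2Cl2, 23 °C
Reagents that add atoms: none
Why: Allylic alcohol oxidation with MnO2 is neutral, so the Z geometry should survive.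

Step 3
Reactants: 4 (Z)-3-iodo-2-methylprop-2-enal; 5 allyl(diisopropylamino)dimethylsilane
Product: 7 (1Z,3S,4R)-1-iodo-2-methylhexa-1,5-diene-3,4-diol, via hydroxy allylsilane 6 (not isolated)
Conditions: 5, n-BuLi, TMEDA, Et2O, 0 °C; (+)-Ipc2BOMe [from (−)-α-pinene], −78 °C; BF3·OEt2; 4, −78 °C; then H2O2, KF, KHCO3, THF/MeOH, 23 °C
Reagents that add atoms: hydrogen peroxide, OO
Why: Brown-type allylboration with the (E)-γ-silylallyl diisopinocampheylborane through a chair transition state (E reagent gives anti, the Ipc2B unit chooses the aldehyde face and so C5), then Tamao oxidation of C–Si with retention, should give the anti diol with C5 S and C6 R.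

Step 4
Reactants: 7 (1Z,3S,4R)-1-iodo-2-methylhexa-1,5-diene-3,4-diol
Product: 8 (4S,5R)-4-[(Z)-1-iodoprop-1-en-2-yl]-2,2-dimethyl-5-vinyl-1,3-dioxolane
Conditions: Me2C(OMe)2, PPTS (cat.), CH2Cl2, 23 °C
Reagents that add atoms: 2,2-dimethoxypropane, COC(C)(C)OC
Why: Acid-catalysed transacetalisation ties the anti diol into a cis-dioxolane, which protects O5/O6 and later steers the C7 face.

Step 5
Reactants: 8 (4S,5R)-4-[(Z)-1-iodoprop-1-en-2-yl]-2,2-dimethyl-5-vinyl-1,3-dioxolane; 9 methyl 2-(bromomethyl)acrylate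
Product: 10 methyl (Z)-2-(bromomethyl)-3-{(4R,5S)-5-[(Z)-1-iodoprop-1-en-2-yl]-2,2-dimethyl-1,3-dioxolan-4-yl}prop-2-enoate
Conditions: 9 (5 equiv), second-generation Hoveyda–Grubbs catalyst RuCl2(H2IMes)(=CH–C6H4-2-OiPr) (10 mol %), CH2Cl2, 40 °C
Reagents that add atoms: none
Why: Olefin cross metathesis of the terminal vinyl group with the 1,1-disubstituted acrylate should give the trisubstituted alkene with the dioxolane trans to the ester (Z by CIP, cis to CH2Br), while the trisubstituted iodoalkene is inert.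

Step 6
Reactants: 11 (E)-3-methylpent-2-en-4-yn-1-ol
Product: 12 (E)-tert-butyldimethyl[(3-methylpent-2-en-4-yn-1-yl)oxy]silane
Conditions: TBSCl, imidazole, CH2Cl2, 0 → 23 °C
Reagents that add atoms: tert-butyldimethylsilyl chloride, CC(C)(C)[Si](C)(C)Cl
Why: Standard silylation protects the primary allylic alcohol that becomes C2–OH.

Step 7
Reactants: 12 (E)-tert-butyldimethyl[(3-methylpent-2-en-4-yn-1-yl)oxy]silane
Product: 14 (E)-5-[(tert-butyldimethylsilyl)oxy]-3-methylpent-3-enal, via dienylborane 13 (not isolated)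
Conditions: Cy2BH (from BH3·SMe2 and cyclohexene), THF, 0 °C; then H2O2, pH 7 phosphate buffer, 0 → 23 °C
Reagents that add atoms: hydrogen peroxide, OO
Why: Anti-Markovnikov hydroboration of the terminal alkyne with a hindered dialkylborane and buffered oxidation should give the dienol, which tautomerises by α-protonation to the β,γ-unsaturated aldehyde with the E alkene untouched.

Step 8
Reactants: 10 allyl bromide (Z; dioxolane 4R,5S); 14 (E)-5-[(tert-butyldimethylsilyl)oxy]-3-methylpent-3-enal
Product: 15 methyl (5S,6R,7R,8R,1(10)E,3Z)-2-(tert-butyldimethylsilyloxy)-8-hydroxy-3-iodo-5,6-(isopropylidenedioxy)-2,3-secogermacra-1(10),3,11(13)-trien-12-oate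
Conditions: In powder, THF/H2O (1:1), 23 °C
Reagents that add atoms: none
Why: Indium-mediated Barbier allylation: the allylindium from the (Z)-bromide should add through C7 in a chair transition state with the dioxolane axial (syn C7/C8), and with C6–H eclipsing the alkene (A(1,3) strain) and the acetal oxygen not chelating in water the aldehyde should approach the C7 face opposite the dioxolane C5 carbon, giving C7 R and C8 R.

Step 9
Reactants: 15 seco hydroxy ester (5S,6R,7R,8R); 16 tiglic acid
Product: 17 methyl (5S,6R,7R,8R,1(10)E,3Z)-2-(tert-butyldimethylsilyloxy)-3-iodo-5,6-(isopropylidenedioxy)-8-tigloyloxy-2,3-secogermacra-1(10),3,11(13)-trien-12-oate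
Conditions: 16, 2,4,6-Cl3C6H2COCl, Et3N, PhMe, 23 °C; then 15, DMAP, 23 °C
Reagents that add atoms: none
Why: Yamaguchi esterification acylates the hindered C8 alcohol through the mixed anhydride, which should outrun lactonisation of that alcohol onto the methyl ester and keeps the tiglate E.

Step 10
Reactants: 17 seco tiglate (5S,6R,7R,8R)
Product: 19 (5S,6R,7R,8R,1(10)E,3Z)-2,5-dihydroxy-3-iodo-8-tigloyloxy-2,3-secogermacra-1(10),3,11(13)-trien-12,6-olide, via triol methyl ester 18 (not isolated)
Conditions: AcOH/THF/H2O (3:1:1), 45 °C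
Reagents that add atoms: none
Why: Acid hydrolysis removes the acetonide and the primary silyl ether, and the C6 hydroxyl should then close the five-membered lactone in preference to the six-membered one from O5; no stereocentre is touched, so the cis ring fusion comes from step 8.

Step 11
Reactants: 19 seco lactone diol (5S,6R,7R,8R)
Product: 20 (1R,5S,6R,7R,8R,10R,3Z)-1,10-epoxy-2,5-dihydroxy-3-iodo-8-tigloyloxy-2,3-secogermacra-3,11(13)-dien-12,6-olide
Conditions: Ti(OiPr)4 (30 mol %), D-(−)-diethyl tartrate (36 mol %), t-BuOOH, 4 Å MS, CH2Cl2, −20 °C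
Reagents that add atoms: tert-butyl hydroperoxide, CC(C)(C)OO
Why: Sharpless asymmetric epoxidation of the primary (E)-trisubstituted allylic alcohol with the D-tartrate should give the trans (1R,10R)-epoxy alcohol (the series opposite to that from geraniol-type alcohols with the L-tartrate), while the electron-poor methylene lactone, tiglate and iodoalkene do not react.

Step 12
Reactants: 20 seco epoxy alcohol (1R,10R)
Product: 22 (1S,5S,6R,7R,8R,10R,3Z)-1,10-epoxy-5-hydroxy-3-iodo-8-tigloyloxy-2,3-secogermacra-3,11(13)-dien-12,6-olid-2-oic acid, via epoxy aldehyde 21 (not isolated)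
Conditions: TEMPO (20 mol %), PhI(OAc)2, CH2Cl2, 23 °C; then NaClO2, NaH2PO4, 2-methylbut-2-ene, t-BuOH/H2O, 0 °C
Reagents that add atoms: sodium chlorite, [Na+].[O-]Cl=O
Why: TEMPO/PhI(OAc)2 oxidation is selective for the primary alcohol over the hindered secondary C5 alcohol, and Pinnick oxidation of the aldehyde should give the glycidic acid without opening the epoxide.

Step 13
Reactants: 22 seco epoxy acid
Product: 23 S-(pyridin-2-yl) (1S,5S,6R,7R,8R,10R,3Z)-1,10-epoxy-5-hydroxy-3-iodo-8-tigloyloxy-2,3-secogermacra-3,11(13)-dien-12,6-olide-2-thioate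
Conditions: 2,2′-dipyridyl disulfide, PPh3, CH2Cl2, 0 → 23 °C
Reagents that add atoms: 2,2′-dipyridyl disulfide, c1ccc(SSc2ccccn2)nc1
Why: Mukaiyama redox condensation activates only the carboxylic acid (acyloxyphosphonium ion) and should give the 2-pyridyl thioester under neutral conditions that spare the epoxide and the secondary alcohol.

Step 14
Reactants: 23 seco iodo thioester
Product: 24 CNP0345622.1, (1S,5S,6R,7R,8R,10R,3Z)-1,10-epoxy-5-hydroxy-2-oxo-8-tigloyloxygermacra-3,11(13)-dien-12,6-olide
Conditions: NiBr2(dme) (30 mol %), 4,4′-di-tert-butyl-2,2′-bipyridine (36 mol %), (Me2N)2C=C(NMe2)2 (TDAE, 2.5 equiv), DMA/THF (1:1), 23 °C, 23 added over 12 h (final 2 mM)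
Reagents that add atoms: none
Why: Proposed new method: zerovalent nickel should insert into the C3–I bond with retention, the vinylnickel is reduced by TDAE to the monovalent stage, adds oxidatively to the C2 acyl–S bond of the 2-pyridyl thioester, and the trivalent acyl(vinyl)nickel releases the enone by C–C reductive elimination; the closest known reaction type is the nickel-catalysed reductive cross-electrophile ketone synthesis (alkyl halides with 2-pyridyl thioesters, vinyl triflates with acid fluorides, both between two molecules) and the palladium/zinc ring closure of iodoalkyl thioesters to macrocyclic ketones. The ten-membered carbocycle closes by reductive elimination from an eleven-membered nickelacycle, formally a 10-exo-trig acyl substitution at C2, and no other ring forms. No stereocentre is created, and the 3Z geometry is carried over because σ-vinylnickel keeps its configuration and the ring can hold only the Z isomer. Ring closure must beat oligomerisation and hydrodeiodination, which slow addition to high dilution and the three turn elements (cis-fused lactone, Z alkene, trans epoxide) should secure. Insertion of the vinylnickel into the C11=C13 methylene lactone would need a strained seven-membered transition state, and the epoxide should survive because the organic reductant leaves no Lewis acidic metal halide. The free C5 hydroxyl needs no protection, so the product is the target itself.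

**Compound list**

1 | prop-2-yn-1-ol | C#CCO | starting material
2 | bromomagnesium (Z)-3-(bromomagnesio)-2-methylprop-2-en-1-olate | Br[Mg]OC/C(C)=C\[Mg]Br | intermediate (not isolated)
3 | (Z)-3-iodo-2-methylprop-2-en-1-ol | OC/C(C)=C\I | intermediate
4 | (Z)-3-iodo-2-methylprop-2-enal | O=C/C(C)=C\I | intermediate
5 | allyl(diisopropylamino)dimethylsilane | C=CC[Si](C)(C)N(C(C)C)C(C)C | starting material
6 | (1Z,3S,4R)-4-[(diisopropylamino)dimethylsilyl]-1-iodo-2-methylhexa-1,5-dien-3-ol (held as its diisopinocampheylborinate) | C=C[C@@H]([Si](C)(C)N(C(C)C)C(C)C)[C@@H](O)/C(C)=C\I | intermediate (not isolated)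
7 | (1Z,3S,4R)-1-iodo-2-methylhexa-1,5-diene-3,4-diol | C=C[C@@H](O)[C@@H](O)/C(C)=C\I | intermediate
8 | (4S,5R)-4-[(Z)-1-iodoprop-1-en-2-yl]-2,2-dimethyl-5-vinyl-1,3-dioxolane | C=C[C@H]1OC(C)(C)O[C@H]1/C(C)=C\I | intermediate
9 | methyl 2-(bromomethyl)acrylate | C=C(CBr)C(=O)OC | starting material
10 | methyl (Z)-2-(bromomethyl)-3-{(4R,5S)-5-[(Z)-1-iodoprop-1-en-2-yl]-2,2-dimethyl-1,3-dioxolan-4-yl}prop-2-enoate | BrC/C(C(=O)OC)=C\[C@H]1OC(C)(C)O[C@H]1/C(C)=C\I | intermediate
11 | (E)-3-methylpent-2-en-4-yn-1-ol | C#C/C(C)=C/CO | starting material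
12 | (E)-tert-butyldimethyl[(3-methylpent-2-en-4-yn-1-yl)oxy]silane | C#C/C(C)=C/CO[Si](C)(C)C(C)(C)C | intermediate
13 | dicyclohexyl{(1E,3E)-5-[(tert-butyldimethylsilyl)oxy]-3-methylpenta-1,3-dien-1-yl}borane | C1CCCCC1B(/C=C/C(C)=C/CO[Si](C)(C)C(C)(C)C)C1CCCCC1 | intermediate (not isolated)
14 | (E)-5-[(tert-butyldimethylsilyl)oxy]-3-methylpent-3-enal | O=CC/C(C)=C/CO[Si](C)(C)C(C)(C)C | intermediate
15 | methyl (5S,6R,7R,8R,1(10)E,3Z)-2-(tert-butyldimethylsilyloxy)-8-hydroxy-3-iodo-5,6-(isopropylidenedioxy)-2,3-secogermacra-1(10),3,11(13)-trien-12-oate | C=C(C(=O)OC)[C@@H]([C@H]1OC(C)(C)O[C@H]1/C(C)=C\I)[C@H](O)C/C(C)=C/CO[Si](C)(C)C(C)(C)C | intermediate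
16 | tiglic acid, (E)-2-methylbut-2-enoic acid | C/C=C(\C)C(=O)O | starting material
17 | methyl (5S,6R,7R,8R,1(10)E,3Z)-2-(tert-butyldimethylsilyloxy)-3-iodo-5,6-(isopropylidenedioxy)-8-tigloyloxy-2,3-secogermacra-1(10),3,11(13)-trien-12-oate | C=C(C(=O)OC)[C@@H]([C@H]1OC(C)(C)O[C@H]1/C(C)=C\I)[C@H](OC(=O)/C(C)=C/C)C/C(C)=C/CO[Si](C)(C)C(C)(C)C | intermediate
18 | methyl (5S,6R,7S,8R,1(10)E,3Z)-2,5,6-trihydroxy-3-iodo-8-tigloyloxy-2,3-secogermacra-1(10),3,11(13)-trien-12-oate | C=C(C(=O)OC)[C@@H]([C@@H](O)[C@@H](O)/C(C)=C\I)[C@H](OC(=O)/C(C)=C/C)C/C(C)=C/CO | intermediate (not isolated)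
19 | (5S,6R,7R,8R,1(10)E,3Z)-2,5-dihydroxy-3-iodo-8-tigloyloxy-2,3-secogermacra-1(10),3,11(13)-trien-12,6-olide | C=C1C(=O)O[C@@H]([C@@H](O)/C(C)=C\I)[C@H]1[C@H](OC(=O)/C(C)=C/C)C/C(C)=C/CO | intermediate
20 | (1R,5S,6R,7R,8R,10R,3Z)-1,10-epoxy-2,5-dihydroxy-3-iodo-8-tigloyloxy-2,3-secogermacra-3,11(13)-dien-12,6-olide | C=C1C(=O)O[C@@H]([C@@H](O)/C(C)=C\I)[C@H]1[C@H](OC(=O)/C(C)=C/C)C[C@@]2(C)O[C@@H]2CO | intermediate
21 | (1S,5S,6R,7R,8R,10R,3Z)-1,10-epoxy-5-hydroxy-3-iodo-2-oxo-8-tigloyloxy-2,3-secogermacra-3,11(13)-dien-12,6-olide (aldehyde) | C=C1C(=O)O[C@@H]([C@@H](O)/C(C)=C\I)[C@H]1[C@H](OC(=O)/C(C)=C/C)C[C@@]2(C)O[C@@H]2C=O | intermediate (not isolated)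
22 | (1S,5S,6R,7R,8R,10R,3Z)-1,10-epoxy-5-hydroxy-3-iodo-8-tigloyloxy-2,3-secogermacra-3,11(13)-dien-12,6-olid-2-oic acid | C=C1C(=O)O[C@@H]([C@@H](O)/C(C)=C\I)[C@H]1[C@H](OC(=O)/C(C)=C/C)C[C@@]2(C)O[C@@H]2C(=O)O | intermediate
23 | S-(pyridin-2-yl) thioester of 22 | C=C1C(=O)O[C@@H]([C@@H](O)/C(C)=C\I)[C@H]1[C@H](OC(=O)/C(C)=C/C)C[C@@]2(C)O[C@@H]2C(=O)Sc1ccccn1 | intermediate
24 | CNP0345622.1, (1S,5S,6R,7R,8R,10R,3Z)-1,10-epoxy-5-hydroxy-2-oxo-8-tigloyloxygermacra-3,11(13)-dien-12,6-olide | C=C1C(=O)O[C@@H]2[C@H]1[C@H](OC(=O)/C(C)=C/C)C[C@@]1(C)O[C@@H]1C(=O)/C=C(/C)[C@@H]2O | target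

**Totals and risks**

Total steps: 14. Longest linear sequence: 12 (steps 1–5 and 8–14; steps 6–7 make the second fragment).

Steps most likely to fail:

1. Step 14 (the step with the new-method label). Oligomerisation or hydrodeiodination may outrun ring closure, the vinylnickel may insert into the methylene lactone, or the acylnickel may lose CO. Fallback with known chemistry, setting out from 20 and returning at 24:
   - TEMPO/PhI(OAc)2 in CH2Cl2 without the chlorite stage gives epoxy aldehyde 21, now isolated.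
   - TESOTf/2,6-lutidine at −78 °C gives the C5 triethylsilyl ether F1.
   - An intramolecular Nozaki–Hiyama–Kishi reaction (CrCl2 in excess, NiCl2 cat., DMSO/THF, 23 °C, 2 mM) closes the same C2–C3 bond to the macrocyclic allylic alcohol F2 as a mixture of C2 epimers.
   - Dess–Martin periodinane/NaHCO3 gives the silyl-protected epoxy enone F3.
   - HF·pyridine/pyridine in THF at 0 °C removes the silyl group to give 24.

2. Step 8. Facial selectivity of the allylindium relative to the dioxolane may be poor, and the new C8 alkoxide may lactonise onto the methyl ester before acylation. Fallback, setting out from 8 and returning at 15: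
   - Cross metathesis of 8 with methyl 2-[(pinacolatoboryl)methyl]acrylate (second-generation Hoveyda–Grubbs catalyst) gives the allylboronate F4.
   - Allylboration of 14 catalysed by a chiral phosphoric acid (TRIP, PhMe, −30 → 23 °C) goes through a closed six-membered transition state (syn), with the aldehyde face set by the catalyst instead of the dioxolane.
   - Hydrolytic work-up gives 15.

3. Step 5. Cross metathesis of the electron-poor 1,1-disubstituted acrylate may be slow and homodimerisation of 8 may dominate. Fallback, setting out from 8 and returning at 10: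
   - OsO4 (cat.)/NaIO4/2,6-lutidine in dioxane/H2O cleaves only the vinyl group to the aldehyde F5.
   - A Morita–Baylis–Hillman reaction with methyl acrylate/DABCO gives the allylic alcohol F6 (carbinol epimers, of no consequence).
   - NBS/Me2S converts F6 with allylic transposition into the (Z)-bromide 10.

Further compounds

F1 | step 14 | (1S,5S,6R,7R,8R,10R,3Z)-1,10-epoxy-3-iodo-2-oxo-8-tigloyloxy-5-(triethylsilyloxy)-2,3-secogermacra-3,11(13)-dien-12,6-olide | C=C1C(=O)O[C@@H]([C@@H](O[Si](CC)(CC)CC)/C(C)=C\I)[C@H]1[C@H](OC(=O)/C(C)=C/C)C[C@@]2(C)O[C@@H]2C=O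
F2 | step 14 | (1R,2RS,5S,6R,7R,8R,10R,3Z)-1,10-epoxy-2-hydroxy-8-tigloyloxy-5-(triethylsilyloxy)germacra-3,11(13)-dien-12,6-olide | C=C1C(=O)O[C@@H]2[C@H]1[C@H](OC(=O)/C(C)=C/C)C[C@@]1(C)O[C@@H]1C(O)/C=C(/C)[C@@H]2O[Si](CC)(CC)CC
F3 | step 14 | (1S,5S,6R,7R,8R,10R,3Z)-1,10-epoxy-2-oxo-8-tigloyloxy-5-(triethylsilyloxy)germacra-3,11(13)-dien-12,6-olide | C=C1C(=O)O[C@@H]2[C@H]1[C@H](OC(=O)/C(C)=C/C)C[C@@]1(C)O[C@@H]1C(=O)/C=C(/C)[C@@H]2O[Si](CC)(CC)CC
F4 | step 8 | methyl (E)-3-{(4R,5S)-5-[(Z)-1-iodoprop-1-en-2-yl]-2,2-dimethyl-1,3-dioxolan-4-yl}-2-[(4,4,5,5-tetramethyl-1,3,2-dioxaborolan-2-yl)methyl]prop-2-enoate | CC1(C)OB(C/C(C(=O)OC)=C\[C@H]2OC(C)(C)O[C@H]2/C(C)=C\I)OC1(C)C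
F5 | step 5 | (4S,5S)-5-[(Z)-1-iodoprop-1-en-2-yl]-2,2-dimethyl-1,3-dioxolane-4-carbaldehyde | O=C[C@H]1OC(C)(C)O[C@H]1/C(C)=C\I
F6 | step 5 | methyl 2-{hydroxy[(4R,5S)-5-[(Z)-1-iodoprop-1-en-2-yl]-2,2-dimethyl-1,3-dioxolan-4-yl]methyl}acrylate (carbinol epimers) | C=C(C(=O)OC)C(O)[C@H]1OC(C)(C)O[C@H]1/C(C)=C\I
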